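Remark on the chemistry (assumption): ring positions are numbered from the phenol carbon (C1 OH, C2 and C4 OMe, C6 chain, C3 and C5 H). Dimethyl squarate, 1‑bromoeicosane and 2,3‑dibromoprop‑1‑ene are taken as purchasable, and all chiral intermediates are racemic.

## Analysis of the target

Target 15 is one benzene ring with four substituents: a free hydroxyl at C1, methoxyls at C2 and C4, and an unbranched C21 chain at C6; C3 and C5 carry hydrogen. It has no stereocentres, so the problem is purely one of regiochemistry on the ring. O1 and O4 are para, so the ring is a hydroquinone methylated on one oxygen only, with a further methoxyl (O2) beside the free hydroxyl. A 4‑alkoxyphenol of this kind is very electron‑rich: it is easily oxidised to a quinone, and C3 and C5 are open to electrophiles. The C21 chain makes every intermediate a wax that is poorly soluble in polar media and at low temperature. The difficulty is that the three ring oxygens must end in two different states, with the free one being the most hindered (between OMe and the chain). Substitution of a preformed trioxygenated arene would have to choose between C6 and C5 and cannot deliver a linear C21 chain cleanly. The plan rests on the para pair O1/O4 flanked by C2–OMe on one side and the C6(chain)–C5(H) edge on the other. Atoms C1–C2–C3–C4 map onto a cyclobutenone (carbinol carbon, methoxy‑bearing alkene carbon, CH, carbonyl carbon) and C6–C5 onto a 1,1‑disubstituted alkene, so O1 and O4 are created in different functional states.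

## Retrosynthetic reasoning

15 ⇒ 14. The O1–CH2 bond of a methoxymethyl acetal is cut first. The oxidation‑prone free phenol then exists only in the last flask. The forward step has to remove an acetal without touching two aryl methyl ethers.

14 ⇒ 13. Next the O4–CH3 bond is cut. In 13 the oxygen at C4 is the only free hydroxyl, so the forward methylation needs no selectivity.

13 ⇒ 10. The ring is cut at C4–C5 and C1 is joined to C4 across the ring. This folds C1–C4 into a four‑membered ring and leaves C5=C6 as a pendant alkene, giving cyclobutenone 10. The cut is made here because in 10 the future O1 is an ether on an sp3 carbon and the future O4 is a ketone, so the two para oxygens cannot be confused. C2–OMe is the enol ether carbon, C3 the ring CH, and the chain sits on the substituted alkene carbon. Cuts at C5–C6 or C1–C6 lead instead to open‑chain polycarbonyl compounds in which the oxygens are alike. In the forward direction, heat must open 10 to ketene 11 with the ether rotating outward, 11 must close to 12, and 12 must enolise to 13.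

10 ⇒ 9 ⇒ 3 + 8. The acetal C–O bond is cut to give tertiary alcohol 9. The bond between the carbinol carbon and the alkene carbon is then cut to give dione 3 and alkenyllithium 8. This is the only C–C bond formed between the two halves before the key step. The forward addition must go to the carbonyl next to the methoxy‑bearing carbon of 3; that carbonyl is ketone‑like, whereas the other is deactivated as a vinylogous ester.

8 ⇒ 7 ⇒ 4 + 5. Reagent 8 comes from bromide 7 by halogen–lithium exchange. Bromide 7 is cut at the allylic C3–C4 bond of the tricosene chain into Grignard reagent 6 (from bromide 4) and the bromoallyl unit 5. Both modes of allylic substitution give the same product, so this one step poses no regiochemical question.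

3 ⇒ 2 ⇒ 1. Dione 3 is squarate 1 with one methoxyl replaced by hydrogen. It is traced back through carbinol 2 by a hydride 1,2‑addition and an acid‑mediated 1,3‑transposition that expels one methoxyl group.

## Alternatives that were turned down

Alternative 1: The ring is opened at C5–C6 into a linear 1,3,5‑triketone with the benzyloxy group between the first two carbonyls, stored as 3‑(benzyloxy)‑2‑heneicosyl‑6‑methyl‑4H‑pyran‑4‑one A1.
- Forward key step: hot aqueous‑ethanolic KOH opens A1, the terminal methyl carbanion adds to the chain ketone, and dehydration and enolisation give 4‑(benzyloxy)‑5‑heneicosylbenzene‑1,3‑diol A2.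
- For: on oxygen differentiation it is stronger than the chosen plan. O1 arrives protected and O2 and O4 arrive free together, so one exhaustive methylation and one hydrogenolysis finish the synthesis. It needs no cryogenic organometallics and no strained or volatile intermediates.
- Against: the open triketone has a second carbanion site, the chain CH2 beside the chain ketone, which can add to the methyl ketone and also close a six‑membered ring. That gives an isomeric arene with a ring methyl and a C20 chain. The desired mode attacks the more hindered ketone, and only small differences in acidity and sterics decide between the two. Hot hydroxide also invites retro‑Claisen cleavage, and a C21 lipid dissolves poorly in aqueous ethanol. A1 itself needs several steps.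
- Comparison: the chosen route gives up the free double methylation and accepts a protecting group. In return, the substitution pattern of 13 follows from connectivity alone, and the key step is neutral and homogeneous.

Alternative 2: Bonds C1–C6 and C2–C3 are cut, giving diethyl 2‑(benzyloxy)malonate A3 and (E)‑pentacos‑3‑en‑2‑one A4.
- Forward key step: NaOEt in ethanol effects Michael addition of A3 to A4, then Claisen condensation of the methyl ketone onto one ester, to give ethyl 1‑(benzyloxy)‑2‑heneicosyl‑4,6‑dioxocyclohexane‑1‑carboxylate A5.
- For: it is convergent, uses simple building blocks and a classical annulation at ordinary temperature, and again delivers O2 and O4 as an equivalent pair.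
- Against: the donor is a tertiary carbanion, and it creates a quaternary carbon next to the chain‑bearing carbon, so the Michael step is hindered and reversible. The ring arrives at the wrong oxidation level and with an extra ester. Decarboxylation at a non‑enolisable β‑keto ester risks retro‑Claisen opening. Dehydrogenation must then compete with β‑elimination of the benzyloxy group, which aromatises without an oxidant and deletes O1. Four steps follow the key step, against two in the chosen route, and two stereocentres are made only to be destroyed.
- Comparison: the chosen route delivers the aromatic oxidation level and all three oxygens directly from the ring‑forming step.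

Alternative 3: Bond C1–C6 is cut, giving the open tetraketide methyl 3,5,7‑trioxooctacosanoate A6.
- Forward key step: dilute aqueous‑methanolic KOH effects aldol addition of the C2 carbanion to the C7 ketone, then dehydration and enolisation, to give methyl 2‑heneicosyl‑4,6‑dihydroxybenzoate A7.
- For: it is the shortest ring construction in concept, with one bond formed from an acyclic chain and both methoxyl oxygens free for a single methylation. On atom economy of the ring‑forming step it equals the chosen route.
- Against: A6 requires polyanion acylation chemistry on a waxy substrate and is prone to lactonisation to a pyranone and to Claisen‑type closure. C1 arrives bearing carbon, not oxygen, so the hindered 2,6‑disubstituted ester must be reduced, oxidised (Dakin or Baeyer–Villiger) and hydrolysed. That is about four steps after methylation.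
- Comparison: the chosen route places oxygen on C1 from the start and needs only two steps after ring formation.

Key step: step 6

## Route

Step 1
Reactants: 1 dimethyl squarate (3,4‑dimethoxycyclobut‑3‑ene‑1,2‑dione)
Product: 2 4‑hydroxy‑2,3‑dimethoxycyclobut‑2‑en‑1‑one (racemic)
Conditions: LiAlH(OtBu)3 (1.1 equiv), THF, −78 → −20 °C; then cold 1 M HCl
Reagents that add atoms: none
Why: The bulky, mild hydride adds once, 1,2, to one of the two equivalent carbonyls of the vinylogous diester, and the resulting alkoxide resists further reduction at low temperature (chemoselective carbonyl reduction). The new stereocentre is racemic and is removed in step 2.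

Step 2
Reactants: 2 4‑hydroxy‑2,3‑dimethoxycyclobut‑2‑en‑1‑one
Product: 3 3‑methoxycyclobut‑3‑ene‑1,2‑dione
Conditions: conc. HCl (cat.), CH2Cl2, 0 °C → rt
Reagents that add atoms: water, O (it delivers the new carbonyl oxygen after the hydroxyl has ionised; an equal amount of water is released)
Why: Acid ionises the allylic hydroxyl to a cyclobutenyl cation stabilised by the methoxyl at its far terminus; water adds there and the hemiketal collapses with loss of methanol. This 1,3‑carbonyl transposition is the standard conversion of squarate 1,2‑adducts into 3‑alkoxycyclobutenediones. Dione 3 is moisture‑sensitive and somewhat volatile, so it is dried, concentrated cold and used at once.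

Step 3
Reactants: 4 1‑bromoeicosane; 5 2,3‑dibromoprop‑1‑ene
Product: 7 2‑bromotricos‑1‑ene, via eicosylmagnesium bromide 6 (not isolated)
Conditions: Mg turnings, THF, 45 °C; then 5 (1.2 equiv), CuI (5 mol %), THF, 0 °C → rt
Reagents that add atoms: none
Why: A primary alkyl Grignard reagent displaces the allylic bromide of 5 (copper‑catalysed allylic substitution) while the vinylic C–Br bond is inert. SN2 and SN2' attack give the same CH2=C(Br)CH2R product, so there is no regiochemical issue.

Step 4
Reactants: 7 2‑bromotricos‑1‑ene; 3 3‑methoxycyclobut‑3‑ene‑1,2‑dione
Product: 9 4‑hydroxy‑3‑methoxy‑4‑(tricos‑1‑en‑2‑yl)cyclobut‑2‑en‑1‑one (racemic), via tricos‑1‑en‑2‑yllithium 8 (not isolated)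
Conditions: t‑BuLi (2.0 equiv), Et2O, −78 °C; then cannulate into 3, THF, −78 °C; NH4Cl (aq)
Reagents that add atoms: none
Why: Bromine–lithium exchange is made irreversible by the second equivalent of t‑BuLi, which destroys t‑BuBr. Alkenyllithium 8 then adds 1,2 to the C2 carbonyl of 3, the ketone‑like carbonyl beside the methoxy‑bearing carbon, because the other carbonyl is deactivated as a vinylogous ester. The carbinol stereocentre forms as a racemate, which is immaterial since step 6 erases it.

Step 5
Reactants: 9 4‑hydroxy‑3‑methoxy‑4‑(tricos‑1‑en‑2‑yl)cyclobut‑2‑en‑1‑one
Product: 10 3‑methoxy‑4‑(methoxymethoxy)‑4‑(tricos‑1‑en‑2‑yl)cyclobut‑2‑en‑1‑one (racemic)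
Conditions: MOMCl, i‑Pr2NEt, n‑Bu4NI (cat.), CH2Cl2, 0 °C → rt
Reagents that add atoms: chloromethyl methyl ether, COCCl
Why: O‑Alkylation of the tertiary alcohol with the highly reactive α‑chloro ether under amine base, with iodide catalysis to help the congested centre. The acetal tolerates heat and K2CO3, and it caps the oxygen so that it cannot add to the ketene in step 6.

Step 6
Reactants: 10 3‑methoxy‑4‑(methoxymethoxy)‑4‑(tricos‑1‑en‑2‑yl)cyclobut‑2‑en‑1‑one
Product: 13 3‑heneicosyl‑5‑methoxy‑4‑(methoxymethoxy)phenol, via dienylketene 11 (not isolated), via cyclohexa‑2,4‑dienone 12 (not isolated)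
Conditions: toluene (degassed, 0.01 M), reflux (110 °C), Ar
Reagents that add atoms: none
Why: Heat opens the strained cyclobutenone 10 by conrotatory 4π electrocyclic cleavage of the bond between the carbonyl carbon and the carbinol carbon, and the lone‑pair donor OCH2OMe rotates outward, so the tricosenyl group turns inward and lies cis to the ketene in 11. Ketene 11 is a hexatriene (ketene C=C, enol ether C=C, 1,1‑disubstituted alkene) that closes by thermal disrotatory 6π electrocyclisation, the ketene carbon bonding to the terminal CH2 (arene bond C4–C5) to form the six‑membered carbocycle 12. Enolisation of 12 is driven by aromatisation and gives phenol 13, whose free hydroxyl is the former ketone oxygen. The closest known reaction type is the thermal ring expansion of 4‑alkenyl‑4‑alkoxy‑ or 4‑hydroxycyclobutenones to hydroquinone derivatives (Moore rearrangement). No stereocentre is formed and the one in 10 is erased on ring opening, so racemic 10 suffices. The selectivity that matters is the sense of rotation: only outward rotation of oxygen gives a ketene that can cyclise, and because the oxygen is an ether, an inward‑rotated ketene has no internal nucleophile and can only revert to 10. The substitution pattern of 13 is fixed by connectivity: carbinol carbon becomes C–OCH2OMe, its methoxy neighbour C–OMe, the ring CH stays CH, the carbonyl becomes C–OH, and the alkene carbons become C(chain) and CH. High dilution and exclusion of air should keep 11 from intermolecular capture and 13 from oxidation.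

Step 7
Reactants: 13 3‑heneicosyl‑5‑methoxy‑4‑(methoxymethoxy)phenol
Product: 14 1‑heneicosyl‑3,5‑dimethoxy‑2‑(methoxymethoxy)benzene
Conditions: MeI, K2CO3, acetone, 50 °C, Ar
Reagents that add atoms: iodomethane, CI
Why: Williamson ether synthesis on the only free phenol, which is unhindered (two ortho hydrogens). The acetal and the existing methyl ether are inert to K2CO3.

Step 8
Reactants: 14 1‑heneicosyl‑3,5‑dimethoxy‑2‑(methoxymethoxy)benzene
Product: 15 6‑heneicosyl‑2,4‑dimethoxyphenol
Conditions: HCl (3 M aq, cat.), MeOH–THF (1:1), 45 °C, Ar
Reagents that add atoms: none
Why: Acid‑catalysed acetal exchange: the methoxymethyl group is transferred to methanol as dimethoxymethane, freeing the hindered C1 phenol. Aryl methyl ethers do not cleave under these conditions, and THF keeps the lipid in solution.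

## Compound list

1 | dimethyl squarate (3,4‑dimethoxycyclobut‑3‑ene‑1,2‑dione) | COC1=C(OC)C(=O)C1=O | starting material
2 | 4‑hydroxy‑2,3‑dimethoxycyclobut‑2‑en‑1‑one (racemic, one enantiomer drawn) | COC1=C(OC)[C@@H](O)C1=O | intermediate
3 | 3‑methoxycyclobut‑3‑ene‑1,2‑dione | COC1=CC(=O)C1=O | intermediate
4 | 1‑bromoeicosane | CCCCCCCCCCCCCCCCCCCCBr | starting material
5 | 2,3‑dibromoprop‑1‑ene | C=C(Br)CBr | starting material
6 | eicosylmagnesium bromide | CCCCCCCCCCCCCCCCCCCC[Mg]Br | intermediate (not isolated)
7 | 2‑bromotricos‑1‑ene | CCCCCCCCCCCCCCCCCCCCCC(Br)=C | intermediate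
8 | tricos‑1‑en‑2‑yllithium | CCCCCCCCCCCCCCCCCCCCCC([Li])=C | intermediate (not isolated)
9 | 4‑hydroxy‑3‑methoxy‑4‑(tricos‑1‑en‑2‑yl)cyclobut‑2‑en‑1‑one (racemic, one enantiomer drawn) | CCCCCCCCCCCCCCCCCCCCCC(=C)[C@]1(O)C(OC)=CC1=O | intermediate
10 | 3‑methoxy‑4‑(methoxymethoxy)‑4‑(tricos‑1‑en‑2‑yl)cyclobut‑2‑en‑1‑one (racemic, one enantiomer drawn) | CCCCCCCCCCCCCCCCCCCCCC(=C)[C@]1(OCOC)C(OC)=CC1=O | intermediate
11 | (3Z)‑3‑methoxy‑4‑(methoxymethoxy)‑5‑methylidenehexacosa‑1,3‑dien‑1‑one (dienylketene) | O=C=C/C(OC)=C(/OCOC)C(=C)CCCCCCCCCCCCCCCCCCCCC | intermediate (not isolated)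
12 | 5‑heneicosyl‑3‑methoxy‑4‑(methoxymethoxy)cyclohexa‑2,4‑dien‑1‑one | O=C1C=C(OC)C(OCOC)=C(CCCCCCCCCCCCCCCCCCCCC)C1 | intermediate (not isolated)
13 | 3‑heneicosyl‑5‑methoxy‑4‑(methoxymethoxy)phenol | CCCCCCCCCCCCCCCCCCCCCc1cc(O)cc(OC)c1OCOC | intermediate
14 | 1‑heneicosyl‑3,5‑dimethoxy‑2‑(methoxymethoxy)benzene | CCCCCCCCCCCCCCCCCCCCCc1cc(OC)cc(OC)c1OCOC | intermediate
15 | 6‑heneicosyl‑2,4‑dimethoxyphenol | CCCCCCCCCCCCCCCCCCCCCc1cc(OC)cc(OC)c1O | target

## Step count and least certain steps

Total step count: 8. Longest linear sequence: 7 steps (steps 1, 2, 4, 5, 6, 7, 8 from 1); step 3 is a one‑step branch that supplies the side chain.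

Step 6 (key step). The monosubstituted ketene 11 may be consumed before it cyclises, by acylating the product phenol or traces of water or by dimerising. The bulky acetal may also erode the outward rotation or be lost thermally, and the product may be oxidised by air. The fallback sets out from alcohol 9 and drops the acetal. Thermolysis of unprotected 9 in degassed toluene should give 2‑heneicosyl‑6‑methoxybenzene‑1,4‑diol F1 by the same ring expansion in its free‑carbinol form. If F1 proves too air‑sensitive to handle, it is oxidised (air or FeCl3) to 2‑heneicosyl‑6‑methoxycyclohexa‑2,5‑diene‑1,4‑dione F2, purified as such and reduced back with Na2S2O4. The two hydroxyls of F1 are then distinguished by hindrance instead of by a protecting group. MeI (1 equiv) and K2CO3 in acetone under argon should alkylate the open C4 hydroxyl in preference to the C1 hydroxyl wedged between the methoxyl and the chain. This returns to the route at 15 and bypasses steps 5, 7 and 8.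

Step 4. Attack may go to the wrong site: the vinylogous ester carbonyl, conjugate addition with loss of methoxide, or deprotonation of the ring CH by the strongly basic lithium reagent. The halogen–lithium exchange may also stall because the waxy bromide crystallises at −78 °C. The fallback sets out from 7: Mg turnings in THF at 50 °C, where 7 is fully soluble, should give (tricos‑1‑en‑2‑yl)magnesium bromide F3. This reagent is less basic and is added to 3 in THF at −40 °C, returning to the route at 9 after NH4Cl work‑up.

Step 5. Etherification at the congested tertiary carbinol may be slow, and long exposure of the strained hydroxy ketone to amine base may degrade it. The fallback sets out from 9 and changes the protecting‑group class. TBSOTf and 2,6‑lutidine in CH2Cl2 at −78 °C should silylate even this hindered alcohol to 4‑[(tert‑butyldimethylsilyl)oxy]‑3‑methoxy‑4‑(tricos‑1‑en‑2‑yl)cyclobut‑2‑en‑1‑one F4. Thermolysis as in step 6 should give 4‑[(tert‑butyldimethylsilyl)oxy]‑3‑heneicosyl‑5‑methoxyphenol F5. MeI and K2CO3 in acetone give tert‑butyl(2‑heneicosyl‑4,6‑dimethoxyphenoxy)dimethylsilane F6, and n‑Bu4NF in THF returns to the route at 15.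

Step 8. The methoxymethyl cation (a formaldehyde equivalent) released on cleavage may alkylate the very electron‑rich ring at C3 or C5, and two arenes may then condense through a methylene bridge. The lipid may also precipitate from methanol and stall the exchange. The fallback sets out from 14 and replaces protic solvolysis by Lewis‑acid transfer of the acetal carbon to sulfur. ZnBr2 and n‑PrSH in CH2Cl2 at 0 °C should cleave the acetal in a solvent that dissolves the lipid, while the thiol captures the electrophile irreversibly. It returns to the route at 15 and no new compound is formed (F0).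

## Further compounds

F1 | step 6 | 2‑heneicosyl‑6‑methoxybenzene‑1,4‑diol | CCCCCCCCCCCCCCCCCCCCCc1cc(O)cc(OC)c1O
F2 | step 6 | 2‑heneicosyl‑6‑methoxycyclohexa‑2,5‑diene‑1,4‑dione | CCCCCCCCCCCCCCCCCCCCCC1=CC(=O)C=C(OC)C1=O
F3 | step 4 | (tricos‑1‑en‑2‑yl)magnesium bromide | CCCCCCCCCCCCCCCCCCCCCC(=C)[Mg]Br
F4 | step 5 | 4‑[(tert‑butyldimethylsilyl)oxy]‑3‑methoxy‑4‑(tricos‑1‑en‑2‑yl)cyclobut‑2‑en‑1‑one (racemic, one enantiomer drawn) | CCCCCCCCCCCCCCCCCCCCCC(=C)[C@]1(O[Si](C)(C)C(C)(C)C)C(OC)=CC1=O
F5 | step 5 | 4‑[(tert‑butyldimethylsilyl)oxy]‑3‑heneicosyl‑5‑methoxyphenol | CCCCCCCCCCCCCCCCCCCCCc1cc(O)cc(OC)c1O[Si](C)(C)C(C)(C)C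
F6 | step 5 | tert‑butyl(2‑heneicosyl‑4,6‑dimethoxyphenoxy)dimethylsilane | CCCCCCCCCCCCCCCCCCCCCc1cc(OC)cc(OC)c1O[Si](C)(C)C(C)(C)C
F0 | step 8 | none | none
A1 | alternative 1 | 3‑(benzyloxy)‑2‑heneicosyl‑6‑methyl‑4H‑pyran‑4‑one | CCCCCCCCCCCCCCCCCCCCCC1=C(OCc2ccccc2)C(=O)C=C(C)O1
A2 | alternative 1 | 4‑(benzyloxy)‑5‑heneicosylbenzene‑1,3‑diol | CCCCCCCCCCCCCCCCCCCCCc1cc(O)cc(O)c1OCc1ccccc1
A3 | alternative 2 | diethyl 2‑(benzyloxy)malonate | CCOC(=O)C(OCc1ccccc1)C(=O)OCC
A4 | alternative 2 | (E)‑pentacos‑3‑en‑2‑one | CC(=O)/C=C/CCCCCCCCCCCCCCCCCCCCC
A5 | alternative 2 | ethyl 1‑(benzyloxy)‑2‑heneicosyl‑4,6‑dioxocyclohexane‑1‑carboxylate (racemic, one diastereomer drawn) | CCCCCCCCCCCCCCCCCCCCC[C@@H]1CC(=O)CC(=O)[C@@]1(OCc1ccccc1)C(=O)OCC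
A6 | alternative 3 | methyl 3,5,7‑trioxooctacosanoate | COC(=O)CC(=O)CC(=O)CC(=O)CCCCCCCCCCCCCCCCCCCCC
A7 | alternative 3 | methyl 2‑heneicosyl‑4,6‑dihydroxybenzoate | CCCCCCCCCCCCCCCCCCCCCc1cc(O)cc(O)c1C(=O)OC
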